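## Retrosynthetic overview

1. Target 12 ⇐ 11 (removal of four O‑methyl groups) ⇐ 10: the pyran ring (ring B) and the lactone ring (ring D) are closed in the same flask, each by a carbonyl oxygen displacing its own secondary mesylate, with inversion at C3 and C3'.
2. 10 ⇐ 9 (one of two formyl groups oxidised) ⇐ 8 (twofold Rieche formylation) ⇐ 7 (mesylation).
3. 7 ⇐ 2 × 4 + ethyl formate (aryllithium addition, then ionic hydrogenation): the CH2 bridge is installed before either heterocycle exists.
4. 4 ⇐ 1 + 2 (copper‑catalysed Grignard opening of the epoxide): sets C4/C4' and the erythro alcohols whose later inversion gives C3/C3'.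
5. Ring order: both benzene rings (rings A and C) are bought; rings B and D are the last bonds made, together.

Assumption: bromide 1 and epoxide 2 are taken as inexpensive catalogue chemicals (2 is otherwise two steps from (2S,3S)-butane-2,3-diol).

## Route

Step 1
Reactants: 1 1-bromo-3,5-dimethoxy-2-methylbenzene; 2 (2S,3S)-2,3-dimethyloxirane
Product: 4 (2S,3S)-3-(3,5-dimethoxy-2-methylphenyl)butan-2-ol, via arylmagnesium bromide 3 (not isolated)
Conditions: Mg, THF, reflux; CuI (10 mol%), −30 °C; 2, −30 °C → rt; H2O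
Reagents that add atoms: none
Why: Copper‑catalysed Grignard opening of an epoxide (SN2, anti): the aryl group attacks one of the two equivalent carbons of the C2‑symmetric epoxide with inversion while the carbinol carbon is untouched, so the erythro (2S,3S) alcohol forms as one stereoisomer, and its benzylic centre is the future C4/C4' (S).

Step 2
Reactants: 4 (2S,3S)-3-(3,5-dimethoxy-2-methylphenyl)butan-2-ol (two molecules)
Product: 7 (2S,3S,2'S,3'S)-3,3'-[methylenebis(3,5-dimethoxy-2-methyl-4,1-phenylene)]di(butan-2-ol), via dilithio species 5 (not isolated), via bridging carbinol 6 (not isolated)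
Conditions: n-BuLi (2.1 equiv), TMEDA, THF, 0 °C → rt; HCO2Et (0.48 equiv), −78 °C → rt; H2O; crude 6 in CH2Cl2, Et3SiH, TFA, 0 °C
Reagents that add atoms: ethyl formate CCOC=O
Why: Directed ortho‑metalation at the ring position between the two methoxy groups (the alkoxide is a spectator), double aryllithium addition to the formate ester, then ionic hydrogenation (Et3SiH/TFA) of the doubly benzylic carbinol flanked by four ortho oxygens; no stereocentre is touched.

Step 3
Reactants: 7 (2S,3S,2'S,3'S)-3,3'-[methylenebis(3,5-dimethoxy-2-methyl-4,1-phenylene)]di(butan-2-ol)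
Product: 8 bis(methanesulfonate) of 7, (2S,3S) in both side chains
Conditions: MsCl (2.5 equiv), Et3N (3 equiv), CH2Cl2, 0 °C
Reagents that add atoms: methanesulfonyl chloride CS(=O)(=O)Cl
Why: Standard mesylation of secondary alcohols; only O–S bonds form, so configuration is retained and the leaving groups for the invertive ring closures are in place.

Step 4
Reactants: 8 bis(methanesulfonate) of 7
Product: 9 3,3'-methylenebis{2,4-dimethoxy-5-methyl-6-[(2S,3S)-3-(methanesulfonyloxy)butan-2-yl]benzaldehyde}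
Conditions: Cl2CHOMe (4 equiv), TiCl4 (5 equiv), CH2Cl2, −78 → −20 °C; ice‑water
Reagents that add atoms: dichloromethyl methyl ether COC(Cl)Cl; water O
Why: Rieche formylation (Friedel–Crafts type) at the only free position of each ring, para to one methoxy group and ortho to the other; the first formyl group deactivates only its own ring, so each ring is formylated once, and no stereocentre is affected.

Step 5
Reactants: 9 3,3'-methylenebis{2,4-dimethoxy-5-methyl-6-[(2S,3S)-3-(methanesulfonyloxy)butan-2-yl]benzaldehyde}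
Product: 10 3-({3-formyl-2,6-dimethoxy-5-methyl-4-[(2S,3S)-3-(methanesulfonyloxy)butan-2-yl]phenyl}methyl)-2,4-dimethoxy-5-methyl-6-[(2S,3S)-3-(methanesulfonyloxy)butan-2-yl]benzoic acid
Conditions: NaClO2 (1.0 equiv), NaH2PO4, 2-methyl-2-butene, t-BuOH/THF/H2O, 0 °C; pH 3, cold extraction; 9 recovered and recycled
Reagents that add atoms: sodium chlorite [Na+].[O-]Cl=O
Why: Pinnick (Lindgren–Kraus) oxidation with one equivalent of oxidant; the two formyl groups are electronically isolated, so the mono‑acid forms statistically (at most about half, separated from neutral 9 by base extraction), and cold acidic work‑up keeps the free acid from displacing its mesylate early.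

Step 6
Reactants: 10 mono‑acid mono‑aldehyde bis‑mesylate
Product: 12 dicitrinone G, via lactone isochromenylium mesylate 11 (not isolated)
Conditions: 2,6-lutidine (1.1 equiv), (CF3)2CHOH, 50 °C; evaporate; BBr3 (10 equiv), CH2Cl2, −78 → 0 °C; H2O
Reagents that add atoms: none
Why: Proposed new method: the ortho carboxylate oxygen of ring C and the ortho formyl oxygen of the 2,4-dimethoxybenzaldehyde unit of ring A (a strongly basic, vinylogous‑carbonate‑type carbonyl) each displace their own secondary mesylate through a six‑membered 6‑exo‑tet transition state with inversion, so the trans‑3,4‑dimethyl lactone (3'R,4'S) and the 6,8‑dimethoxyisochromenylium ion (3R,4S; an O‑methylated quinone methide) form in one operation, after which BBr3 cleaves the four aryl methyl ethers and water releases the quinone methide; the closest known reactions are invertive carboxylate/mesylate lactonisation and neighbouring‑group participation of carbonyl oxygen in sulfonate solvolysis giving cyclic oxocarbenium ions.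

## Compound list

1 | 1-bromo-3,5-dimethoxy-2-methylbenzene | Cc1c(Br)cc(OC)cc1OC | starting material
2 | (2S,3S)-2,3-dimethyloxirane | C[C@@H]1O[C@H]1C | starting material
3 | (3,5-dimethoxy-2-methylphenyl)magnesium bromide | Cc1c([Mg]Br)cc(OC)cc1OC | intermediate
4 | (2S,3S)-3-(3,5-dimethoxy-2-methylphenyl)butan-2-ol | Cc1c(OC)cc(OC)cc1[C@H](C)[C@H](C)O | intermediate
5 | lithium (2S,3S)-3-(4-lithio-3,5-dimethoxy-2-methylphenyl)butan-2-olate | Cc1c(OC)c([Li])c(OC)cc1[C@H](C)[C@H](C)O[Li] | intermediate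
6 | bis{4-[(2S,3S)-3-hydroxybutan-2-yl]-2,6-dimethoxy-3-methylphenyl}methanol | OC(c1c(OC)c(C)c([C@H](C)[C@H](C)O)cc1OC)c1c(OC)c(C)c([C@H](C)[C@H](C)O)cc1OC | intermediate
7 | (2S,3S,2'S,3'S)-3,3'-[methylenebis(3,5-dimethoxy-2-methyl-4,1-phenylene)]di(butan-2-ol) | C(c1c(OC)c(C)c([C@H](C)[C@H](C)O)cc1OC)c1c(OC)c(C)c([C@H](C)[C@H](C)O)cc1OC | intermediate
8 | bis(methanesulfonate) of 7, (2S,3S) side chains | C(c1c(OC)c(C)c([C@H](C)[C@H](C)OS(C)(=O)=O)cc1OC)c1c(OC)c(C)c([C@H](C)[C@H](C)OS(C)(=O)=O)cc1OC | intermediate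
9 | 3,3'-methylenebis{2,4-dimethoxy-5-methyl-6-[(2S,3S)-3-(methanesulfonyloxy)butan-2-yl]benzaldehyde} | C(c1c(OC)c(C)c([C@H](C)[C@H](C)OS(C)(=O)=O)c(C=O)c1OC)c1c(OC)c(C)c([C@H](C)[C@H](C)OS(C)(=O)=O)c(C=O)c1OC | intermediate
10 | 3-({3-formyl-2,6-dimethoxy-5-methyl-4-[(2S,3S)-3-(methanesulfonyloxy)butan-2-yl]phenyl}methyl)-2,4-dimethoxy-5-methyl-6-[(2S,3S)-3-(methanesulfonyloxy)butan-2-yl]benzoic acid | C(c1c(OC)c(C)c([C@H](C)[C@H](C)OS(C)(=O)=O)c(C=O)c1OC)c1c(OC)c(C)c([C@H](C)[C@H](C)OS(C)(=O)=O)c(C(=O)O)c1OC | intermediate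
11 | (3R,4S)-7-{[(3R,4S)-6,8-dimethoxy-3,4,5-trimethyl-1-oxo-3,4-dihydro-1H-isochromen-7-yl]methyl}-6,8-dimethoxy-3,4,5-trimethyl-3,4-dihydroisochromenylium methanesulfonate | C(c1c(OC)c(C)c2c(c1OC)C=[O+][C@H](C)[C@H]2C)c1c(OC)c(C)c2c(c1OC)C(=O)O[C@H](C)[C@H]2C.CS(=O)(=O)[O-] | intermediate
12 | dicitrinone G, (3R,4S)-7-{[(3R,4S)-6-hydroxy-3,4,5-trimethyl-8-oxo-4,8-dihydro-3H-isochromen-7-yl]methyl}-6,8-dihydroxy-3,4,5-trimethylisochroman-1-one | CC1=C2C(=CO[C@H](C)[C@H]2C)C(=O)C(Cc2c(O)c(C)c3c(c2O)C(=O)O[C@H](C)[C@H]3C)=C1O | target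

## Count and risks

Total step count: 6 (step 2 is telescoped, the crude carbinol is not purified). Longest linear sequence: 6.

Most likely to fail, first: step 6. The carbonyl‑oxygen closure of the aldehyde half has no direct precedent; elimination to a styrene, or loss of stereochemical integrity at C3, could compete. The fallback sets out from 9 and comes back at 12. Both formyl groups are oxidised (excess NaClO2, NaH2PO4, 2-methyl-2-butene) to the diacid bis-mesylate F1. K2CO3 in MeCN at 60 °C then closes both rings by the well‑known invertive carboxylate displacement to the C2‑symmetric bis-lactone F2. One lactone is reduced with iBu2AlH (1.0 equiv, CH2Cl2, −78 °C; statistical, F2 recovered) to the lactone lactol F3. BBr3 ionises the lactol to the same isochromenylium ion and removes the methyl groups to give 12. The pyran ring then comes from a lactone by reduction, not from C3–O bond formation by a formyl oxygen.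

Second: step 4. TiCl4 may ionise the mesylates, or the electrophile may attack ipso at the bridge carbon and cleave the electron‑rich diarylmethane. The fallback sets out from 8 and comes back at 9. Both free ring positions are brominated with N-bromosuccinimide (MeCN, 0 °C) to the dibromide F4. Bromine–magnesium exchange with nBu3MgLi (THF, −10 °C) and a DMF quench then give 9. The C–C bond is made by an aryl‑metal, and no strong Lewis acid meets the substrate.

Third: step 5. The yield is capped at about half by statistics, the three‑component mixture must be separated, and the acid may close its lactone early. An early closure is harmless for stereochemistry, because it also proceeds with inversion. The fallback sets out from 4 and comes back at 11, and it distinguishes the two halves by a bromine atom from the start: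

- Dianion 5 is quenched with DMF to give the aldehyde F5.
- N-bromosuccinimide (MeCN) brominates the free ring position to give the bromo aldehyde F6.
- F6, as its sodium alkoxide (NaH), is added at −78 °C to a second portion of dianion 5 to give the unsymmetrical carbinol F7.
- Et3SiH/TFA reduces F7 to the monobromo diol F8.
- MsCl/Et3N gives the bromo bis-mesylate F9.
- Bromine–magnesium exchange (nBu3MgLi, −10 °C), CO2, then warming to 50 °C lets the carboxylate displace its mesylate with inversion to give the lactone mesylate F10.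
- Rieche formylation of the one remaining ring position gives the lactone aldehyde mesylate F11.
- Heating F11 in (CF3)2CHOH closes the pyran ring to 11.

## Further compounds

F1 | step 6 | 3,3'-methylenebis{2,4-dimethoxy-5-methyl-6-[(2S,3S)-3-(methanesulfonyloxy)butan-2-yl]benzoic acid} | C(c1c(OC)c(C)c([C@H](C)[C@H](C)OS(C)(=O)=O)c(C(=O)O)c1OC)c1c(OC)c(C)c([C@H](C)[C@H](C)OS(C)(=O)=O)c(C(=O)O)c1OC
F2 | step 6 | 7,7'-methylenebis[(3R,4S)-6,8-dimethoxy-3,4,5-trimethylisochroman-1-one] | C(c1c(OC)c(C)c2c(c1OC)C(=O)O[C@H](C)[C@H]2C)c1c(OC)c(C)c2c(c1OC)C(=O)O[C@H](C)[C@H]2C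
F3 | step 6 | (3R,4S)-7-{[(3R,4S)-1-hydroxy-6,8-dimethoxy-3,4,5-trimethylisochroman-7-yl]methyl}-6,8-dimethoxy-3,4,5-trimethylisochroman-1-one (lactol epimers) | C(c1c(OC)c(C)c2c(c1OC)C(O)O[C@H](C)[C@H]2C)c1c(OC)c(C)c2c(c1OC)C(=O)O[C@H](C)[C@H]2C
F4 | step 4 | bis{3-bromo-2,6-dimethoxy-5-methyl-4-[(2S,3S)-3-(methanesulfonyloxy)butan-2-yl]phenyl}methane | C(c1c(OC)c(C)c([C@H](C)[C@H](C)OS(C)(=O)=O)c(Br)c1OC)c1c(OC)c(C)c([C@H](C)[C@H](C)OS(C)(=O)=O)c(Br)c1OC
F5 | step 5 | 4-[(2S,3S)-3-hydroxybutan-2-yl]-2,6-dimethoxy-3-methylbenzaldehyde | O=Cc1c(OC)c(C)c([C@H](C)[C@H](C)O)cc1OC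
F6 | step 5 | 3-bromo-4-[(2S,3S)-3-hydroxybutan-2-yl]-2,6-dimethoxy-5-methylbenzaldehyde | O=Cc1c(OC)c(C)c([C@H](C)[C@H](C)O)c(Br)c1OC
F7 | step 5 | {3-bromo-4-[(2S,3S)-3-hydroxybutan-2-yl]-2,6-dimethoxy-5-methylphenyl}{4-[(2S,3S)-3-hydroxybutan-2-yl]-2,6-dimethoxy-3-methylphenyl}methanol (carbinol epimers) | OC(c1c(OC)c(C)c([C@H](C)[C@H](C)O)c(Br)c1OC)c1c(OC)c(C)c([C@H](C)[C@H](C)O)cc1OC
F8 | step 5 | (2S,3S)-3-[3-bromo-4-({4-[(2S,3S)-3-hydroxybutan-2-yl]-2,6-dimethoxy-3-methylphenyl}methyl)-2,6-dimethoxy... monobromo analogue of 7 (bromine at the free position of one ring) | C(c1c(OC)c(C)c([C@H](C)[C@H](C)O)c(Br)c1OC)c1c(OC)c(C)c([C@H](C)[C@H](C)O)cc1OC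
F9 | step 5 | bis(methanesulfonate) of F8, (2S,3S) side chains | C(c1c(OC)c(C)c([C@H](C)[C@H](C)OS(C)(=O)=O)c(Br)c1OC)c1c(OC)c(C)c([C@H](C)[C@H](C)OS(C)(=O)=O)cc1OC
F10 | step 5 | (3R,4S)-7-({4-[(2S,3S)-3-(methanesulfonyloxy)butan-2-yl]-2,6-dimethoxy-3-methylphenyl}methyl)-6,8-dimethoxy-3,4,5-trimethylisochroman-1-one | C(c1c(OC)c(C)c2c(c1OC)C(=O)O[C@H](C)[C@H]2C)c1c(OC)c(C)c([C@H](C)[C@H](C)OS(C)(=O)=O)cc1OC
F11 | step 5 | (3R,4S)-7-({3-formyl-2,6-dimethoxy-5-methyl-4-[(2S,3S)-3-(methanesulfonyloxy)butan-2-yl]phenyl}methyl)-6,8-dimethoxy-3,4,5-trimethylisochroman-1-one | C(c1c(OC)c(C)c2c(c1OC)C(=O)O[C@H](C)[C@H]2C)c1c(OC)c(C)c([C@H](C)[C@H](C)OS(C)(=O)=O)c(C=O)c1OC
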